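**Target:** CNP0179134.2, methyl (3aS,4S,5S,6E,10E,11aR)-5-acetoxy-10-(hydroxymethyl)-4-(methacryloyloxy)-3-methylidene-2-oxo-2,3,3a,4,5,8,9,11a-octahydrocyclodeca[b]furan-6-carboxylate. It is a (6R,7S,8S,9S)-germacra-1(10),4-dien-6,12-olide in which both ring olefins are ring-cis and the lactone is trans-fused.

## Retrosynthetic overview

1. The ten-membered ring is closed last by ring-closing metathesis at C1=C10 of lactone 27; the γ-lactone is formed before the carbocycle.
2. The lactone comes from O6 closing on the C12 methyl ester after desilylation; O9 is acetylated and O8 methacryloylated before that.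
3. Key bond C7–C8: Barbier coupling of a 2-(methoxycarbonyl)allylindium with α-hydroxy aldehyde 21. The reagent is an ester homoenolate (β′-acrylate anion) equivalent made from bromide 15, so the acrylate β-carbon C7 acts as a nucleophile toward the aldehyde carbon C8; the step sets C7 and C8.
4. Fragment 1 (bromide 15) comes from 2-butyne-1,4-diol, but-3-enylzinc bromide, methyl propiolate (asymmetric alkynylation sets C6) and formaldehyde (C13).
5. Fragment 2 (aldehyde 21) comes from crotonaldehyde and methyl acrylate (Morita–Baylis–Hillman, Sharpless kinetic resolution sets C9, ozonolysis).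

Assumption: atoms are labelled C1–C15 as in germacranolides (C6 lactone carbinol, C7 lactone methine, C8 methacrylate carbon, C9 acetate carbon, C12 lactone carbonyl, C13 exocyclic methylene, C14 ester carbon, C15 hydroxymethyl), TBS = tert-butyldimethylsilyl, and the ProPhenol antipode that delivers the alkyne to the Si face of enal 7 is taken to be (S,S) (its mirror image is used if the sense is the opposite).

## Route

Step 1
Reactants: 1 2-butyne-1,4-diol
Product: 2 4-[(tert-butyldimethylsilyl)oxy]but-2-yn-1-ol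
Conditions: TBSCl (1 equiv), imidazole, THF, 0 °C, diol in threefold excess
Reagents that add atoms: tert-butyldimethylsilyl chloride (TBSCl) CC(C)(C)[Si](C)(C)Cl
Why: Statistical monosilylation of a symmetrical diol used in excess (silyl ether formation); no stereocentre is involved.

Step 2
Reactants: 2 4-[(tert-butyldimethylsilyl)oxy]but-2-yn-1-ol
Product: 4 (Z)-4-[(tert-butyldimethylsilyl)oxy]-3-iodobut-2-en-1-ol, via cyclic vinylalanate 3 (not isolated)
Conditions: NaAlH2(OCH2CH2OMe)2, THF, 0 °C; then I2, −78 °C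
Reagents that add atoms: iodine II
Why: Hydroxyl-directed trans-hydroalumination of the propargylic alcohol (hydride to C5, aluminium on C4) followed by iodinolysis with retention places C6 and iodine cis, which fixes the C4=C5 geometry of the target.

Step 3
Reactants: 4 (Z)-4-[(tert-butyldimethylsilyl)oxy]-3-iodobut-2-en-1-ol; 5 but-3-enylzinc bromide
Product: 6 (E)-3-{[(tert-butyldimethylsilyl)oxy]methyl}hepta-2,6-dien-1-ol
Conditions: PdCl2(dppf) (3 mol %), THF, 0 °C to rt, 2.5 equiv of 5
Reagents that add atoms: none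
Why: Negishi sp2–sp3 cross-coupling proceeds with retention at the alkenyl iodide, so the butenyl chain (C3) ends cis to C6 and the silyloxymethyl group (C15) trans to it.

Step 4
Reactants: 6 (E)-3-{[(tert-butyldimethylsilyl)oxy]methyl}hepta-2,6-dien-1-ol
Product: 7 (E)-3-{[(tert-butyldimethylsilyl)oxy]methyl}hepta-2,6-dienal
Conditions: activated MnO2, CH2Cl2, rt
Reagents that add atoms: none
Why: Chemoselective allylic oxidation on the MnO2 surface gives the enal under neutral conditions without isomerising the trisubstituted olefin.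

Step 5
Reactants: 7 (E)-3-{[(tert-butyldimethylsilyl)oxy]methyl}hepta-2,6-dienal; 8 methyl propiolate
Product: 10 methyl (4R,5E)-4-hydroxy-6-{[(tert-butyldimethylsilyl)oxy]methyl}deca-5,9-dien-2-ynoate, via zinc acetylide 9 (not isolated)
Conditions: Me2Zn (3 equiv), (S,S)-ProPhenol (10 mol %), Ph3P=O (20 mol %), toluene, 4 °C
Reagents that add atoms: none
Why: Dinuclear zinc–ProPhenol catalysed asymmetric alkynylation of an enal; Si-face delivery of the propiolate sets C6 as R (the configuration kept to the target).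

Step 6
Reactants: 10 methyl (4R,5E)-4-hydroxy-6-{[(tert-butyldimethylsilyl)oxy]methyl}deca-5,9-dien-2-ynoate
Product: 11 methyl (4R,5E)-4-[(tert-butyldimethylsilyl)oxy]-6-{[(tert-butyldimethylsilyl)oxy]methyl}deca-5,9-dien-2-ynoate
Conditions: TBSCl, imidazole, DMF, 0 °C to rt
Reagents that add atoms: tert-butyldimethylsilyl chloride (TBSCl) CC(C)(C)[Si](C)(C)Cl
Why: Silylation of the propargylic alcohol blocks O6 so that the later 2-(hydroxymethyl)enoate cannot close to a butenolide; the stereocentre is untouched.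

Step 7
Reactants: 11 methyl (4R,5E)-4-[(tert-butyldimethylsilyl)oxy]-6-{[(tert-butyldimethylsilyl)oxy]methyl}deca-5,9-dien-2-ynoate
Product: 13 methyl (2Z,4R,5E)-2-(hydroxymethyl)-4-[(tert-butyldimethylsilyl)oxy]-6-{[(tert-butyldimethylsilyl)oxy]methyl}deca-2,5,9-trienoate, via α-aluminoacrylate 12 (not isolated)
Conditions: iBu2AlH, N-methylmorpholine N-oxide, THF, 0 °C; then monomeric HCHO, 0 °C to rt
Reagents that add atoms: formaldehyde C=O
Why: Syn-hydroalumination of the ynoate (hydride to C7, aluminium to C11: vinylalumination) and aldol capture by formaldehyde attach C13 to C11 in one operation.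

Step 8
Reactants: 13 methyl (2Z,4R,5E)-2-(hydroxymethyl)-4-[(tert-butyldimethylsilyl)oxy]-6-{[(tert-butyldimethylsilyl)oxy]methyl}deca-2,5,9-trienoate
Product: 15 methyl (2Z,4R,5E)-2-(bromomethyl)-4-[(tert-butyldimethylsilyl)oxy]-6-{[(tert-butyldimethylsilyl)oxy]methyl}deca-2,5,9-trienoate, via E-bromide 14 (not isolated)
Conditions: CBr4, PPh3, CH2Cl2, 0 °C; then LiBr (0.3 equiv), acetone, 40 °C
Reagents that add atoms: carbon tetrabromide BrC(Br)(Br)Br
Why: Appel bromination of the primary allylic alcohol, then bromide-mediated SN2′/SN2′ equilibration to the thermodynamic isomer with C6 trans to the ester and cis to CH2Br.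

Step 9
Reactants: 16 (E)-crotonaldehyde; 17 methyl acrylate
Product: 18 methyl (4E)-3-hydroxy-2-methylidenehex-4-enoate (racemic)
Conditions: DABCO (0.2 equiv), neat, rt, several days
Reagents that add atoms: none
Why: Morita–Baylis–Hillman reaction joins C9 to C10 and delivers the acrylate unit C10(=CH2)–C14 in one step.

Step 10
Reactants: 18 methyl (4E)-3-hydroxy-2-methylidenehex-4-enoate (racemic)
Product: 19 methyl (3R,4E)-3-hydroxy-2-methylidenehex-4-enoate
Conditions: Ti(OiPr)4 (15 mol %), D-(−)-diisopropyl tartrate (18 mol %), tBuOOH (0.6 equiv), 4 Å MS, CH2Cl2, −20 °C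
Reagents that add atoms: none
Why: Sharpless kinetic resolution: with the D-tartrate the (S)-alcohol is epoxidised at its electron-rich propenyl group (the acrylate olefin is inert), leaving the (R)-alcohol that carries the C9 configuration.

Step 11
Reactants: 19 methyl (3R,4E)-3-hydroxy-2-methylidenehex-4-enoate
Product: 21 methyl (3S)-3-hydroxy-2-methylidene-4-oxobutanoate, via ozonide 20 (not isolated)
Conditions: O3 (1 equiv, indicator end-point), CH2Cl2, −78 °C; then Me2S; used crude
Reagents that add atoms: ozone [O-][O+]=O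
Why: Ozonolysis cleaves the electron-rich disubstituted olefin much faster than the acrylate and unveils the C8 aldehyde; C9 is unchanged (the descriptor becomes S by priority only).

Step 12
Reactants: 15 methyl (2Z,4R,5E)-2-(bromomethyl)-4-[(tert-butyldimethylsilyl)oxy]-6-{[(tert-butyldimethylsilyl)oxy]methyl}deca-2,5,9-trienoate; 21 methyl (3S)-3-hydroxy-2-methylidene-4-oxobutanoate
Product: 23 methyl (3S,4S,5R,6R,7E)-3,4-dihydroxy-5-(3-methoxy-3-oxoprop-1-en-2-yl)-2-methylidene-6-[(tert-butyldimethylsilyl)oxy]-8-{[(tert-butyldimethylsilyl)oxy]methyl}dodeca-7,11-dienoate, via allylindium 22 (not isolated)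
Conditions: In powder (1.5 equiv), THF/H2O 1:1, rt, 2 equiv of 21
Reagents that add atoms: none
Why: Aqueous indium Barbier allylation in which the 2-(methoxycarbonyl)allylindium, an ester homoenolate equivalent, bonds its γ-carbon C7 (an acrylate β-carbon) to the aldehyde carbon C8. The Z-configured reagent reacts through a Zimmerman–Traxler chair with the C6 substituent axial (7,8-syn), the α-hydroxyl of 21 chelates indium (8,9-syn), and the aldehyde is expected to enter anti to the bulky C6 silyloxy group whose H eclipses the allyl plane, giving C7 (R here, S after lactonisation by priority) and C8 (S).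

Step 13
Reactants: 23 (the 8,9-diol named in step 12)
Product: 24 methyl (3S,4S,5R,6R,7E)-3-acetoxy-4-hydroxy-5-(3-methoxy-3-oxoprop-1-en-2-yl)-2-methylidene-6-[(tert-butyldimethylsilyl)oxy]-8-{[(tert-butyldimethylsilyl)oxy]methyl}dodeca-7,11-dienoate
Conditions: AcCl (1.05 equiv), 2,4,6-collidine, CH2Cl2, −78 °C
Reagents that add atoms: acetyl chloride CC(=O)Cl
Why: Kinetic, regioselective acetylation of the less hindered allylic C9 hydroxyl over the C8 hydroxyl flanked by the branched C7 methine; the non-nucleophilic base avoids SN2′ chemistry of the new allylic acetate.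

Step 14
Reactants: 24 (the 9-acetate named in step 13)
Product: 25 methyl (3S,4S,5R,6R,7E)-3-acetoxy-4-(methacryloyloxy)-5-(3-methoxy-3-oxoprop-1-en-2-yl)-2-methylidene-6-[(tert-butyldimethylsilyl)oxy]-8-{[(tert-butyldimethylsilyl)oxy]methyl}dodeca-7,11-dienoate
Conditions: methacrylic anhydride (3 equiv), Sc(OTf)3 (5 mol %), MeCN, −20 °C
Reagents that add atoms: methacrylic anhydride CC(=C)C(=O)OC(=O)C(C)=C
Why: Lewis-acid-catalysed acylation esterifies the hindered C8 hydroxyl without amine nucleophiles (which would displace the C9 allylic acetate by SN2′) and without base-induced acetyl migration; no stereocentre is affected.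

Step 15
Reactants: 25 (the 8-methacrylate 9-acetate named in step 14)
Product: 27 methyl (3S,4S)-3-acetoxy-4-{(2R,3S)-2-[(1E)-2-(hydroxymethyl)hexa-1,5-dien-1-yl]-4-methylidene-5-oxooxolan-3-yl}-4-(methacryloyloxy)-2-methylidenebutanoate, via desilylated hydroxy ester 26 (not isolated)
Conditions: HF·pyridine, THF, 0 °C to rt; then PPTS (10 mol %), CH2Cl2, rt
Reagents that add atoms: none
Why: Fluoride cleaves both silyl ethers and the freed C6 hydroxyl closes the five-membered lactone on the C12 methyl ester (acid-catalysed transesterification) with retention at C6 and C7, giving the trans lactone (C5 and C8 trans).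

Step 16
Reactants: 27 (the lactone named in step 15)
Product: 28 CNP0179134.2 (target)
Conditions: second-generation Hoveyda–Grubbs catalyst (10 mol %), toluene (1 mM), 80 °C
Reagents that add atoms: none
Why: Ring-closing metathesis between the terminal vinyl group (C1) and the C10 methylene forms the ten-membered ring; the ring-cis trisubstituted enoate (C2 cis to C9, ester trans to C2) is the less strained and thermodynamically preferred isomer in a ring that already holds one cis olefin.

## Compound list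

CIP descriptors are those of each compound as named. C7 reads R while O6 carries silicon and S afterwards; this is a priority change only, not a change in space.

1 | 2-butyne-1,4-diol | OCC#CCO | starting material
2 | 4-[(tert-butyldimethylsilyl)oxy]but-2-yn-1-ol | OCC#CCO[Si](C)(C)C(C)(C)C | intermediate
3 | sodium cyclic vinylalanate of 2 (five-membered O–Al–C ring, two 2-methoxyethoxy groups on Al) | [Na+].COCCO[Al-]1(OCCOC)OCC=C1CO[Si](C)(C)C(C)(C)C | intermediate (not isolated)
4 | (Z)-4-[(tert-butyldimethylsilyl)oxy]-3-iodobut-2-en-1-ol | OC/C=C(\I)CO[Si](C)(C)C(C)(C)C | intermediate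
5 | but-3-enylzinc bromide (THF solution) | C=CCC[Zn]Br | starting material
6 | (E)-3-{[(tert-butyldimethylsilyl)oxy]methyl}hepta-2,6-dien-1-ol | OC/C=C(\CCC=C)CO[Si](C)(C)C(C)(C)C | intermediate
7 | (E)-3-{[(tert-butyldimethylsilyl)oxy]methyl}hepta-2,6-dienal | O=C/C=C(\CCC=C)CO[Si](C)(C)C(C)(C)C | intermediate
8 | methyl propiolate | C#CC(=O)OC | starting material
9 | methyl 3-(methylzincio)prop-2-ynoate | C[Zn]C#CC(=O)OC | intermediate (not isolated)
10 | methyl (4R,5E)-4-hydroxy-6-{[(TBS)oxy]methyl}deca-5,9-dien-2-ynoate | COC(=O)C#C[C@H](O)/C=C(/CO[Si](C)(C)C(C)(C)C)CCC=C | intermediate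
11 | methyl (4R,5E)-4-[(TBS)oxy]-6-{[(TBS)oxy]methyl}deca-5,9-dien-2-ynoate | COC(=O)C#C[C@H](O[Si](C)(C)C(C)(C)C)/C=C(/CO[Si](C)(C)C(C)(C)C)CCC=C | intermediate
12 | methyl (2E,4R,5E)-2-(diisobutylalumanyl)-4-[(TBS)oxy]-6-{[(TBS)oxy]methyl}deca-2,5,9-trienoate | COC(=O)/C([Al](CC(C)C)CC(C)C)=C\[C@H](O[Si](C)(C)C(C)(C)C)/C=C(/CO[Si](C)(C)C(C)(C)C)CCC=C | intermediate (not isolated)
13 | methyl (2Z,4R,5E)-2-(hydroxymethyl)-4-[(TBS)oxy]-6-{[(TBS)oxy]methyl}deca-2,5,9-trienoate | COC(=O)/C(CO)=C\[C@H](O[Si](C)(C)C(C)(C)C)/C=C(/CO[Si](C)(C)C(C)(C)C)CCC=C | intermediate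
14 | methyl (2E,4R,5E)-2-(bromomethyl)-4-[(TBS)oxy]-6-{[(TBS)oxy]methyl}deca-2,5,9-trienoate | COC(=O)/C(CBr)=C\[C@H](O[Si](C)(C)C(C)(C)C)/C=C(/CO[Si](C)(C)C(C)(C)C)CCC=C | intermediate (not isolated)
15 | methyl (2Z,4R,5E)-2-(bromomethyl)-4-[(TBS)oxy]-6-{[(TBS)oxy]methyl}deca-2,5,9-trienoate | COC(=O)/C(CBr)=C/[C@H](O[Si](C)(C)C(C)(C)C)/C=C(/CO[Si](C)(C)C(C)(C)C)CCC=C | intermediate
16 | (E)-crotonaldehyde | C/C=C/C=O | starting material
17 | methyl acrylate | C=CC(=O)OC | starting material
18 | methyl (4E)-3-hydroxy-2-methylidenehex-4-enoate (racemic) | COC(=O)C(=C)C(O)/C=C/C | intermediate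
19 | methyl (3R,4E)-3-hydroxy-2-methylidenehex-4-enoate | COC(=O)C(=C)[C@H](O)/C=C/C | intermediate
20 | methyl 2-[(S)-hydroxy(5-methyl-1,2,4-trioxolan-3-yl)methyl]prop-2-enoate (ozonide) | COC(=O)C(=C)[C@H](O)C1OOC(C)O1 | intermediate (not isolated)
21 | methyl (3S)-3-hydroxy-2-methylidene-4-oxobutanoate | COC(=O)C(=C)[C@H](O)C=O | intermediate
22 | methyl (2Z,4R,5E)-2-[(dibromoindiganyl)methyl]-4-[(TBS)oxy]-6-{[(TBS)oxy]methyl}deca-2,5,9-trienoate (allylindium, simplest formulation) | COC(=O)/C(C[In](Br)Br)=C/[C@H](O[Si](C)(C)C(C)(C)C)/C=C(/CO[Si](C)(C)C(C)(C)C)CCC=C | intermediate (not isolated)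
23 | methyl (3S,4S,5R,6R,7E)-3,4-dihydroxy-5-(3-methoxy-3-oxoprop-1-en-2-yl)-2-methylidene-6-[(TBS)oxy]-8-{[(TBS)oxy]methyl}dodeca-7,11-dienoate | COC(=O)C(=C)[C@H](O)[C@@H](O)[C@@H](C(=C)C(=O)OC)[C@H](O[Si](C)(C)C(C)(C)C)/C=C(/CO[Si](C)(C)C(C)(C)C)CCC=C | intermediate
24 | methyl (3S,4S,5R,6R,7E)-3-acetoxy-4-hydroxy-5-(3-methoxy-3-oxoprop-1-en-2-yl)-2-methylidene-6-[(TBS)oxy]-8-{[(TBS)oxy]methyl}dodeca-7,11-dienoate | COC(=O)C(=C)[C@H](OC(C)=O)[C@@H](O)[C@@H](C(=C)C(=O)OC)[C@H](O[Si](C)(C)C(C)(C)C)/C=C(/CO[Si](C)(C)C(C)(C)C)CCC=C | intermediate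
25 | methyl (3S,4S,5R,6R,7E)-3-acetoxy-4-(methacryloyloxy)-5-(3-methoxy-3-oxoprop-1-en-2-yl)-2-methylidene-6-[(TBS)oxy]-8-{[(TBS)oxy]methyl}dodeca-7,11-dienoate | COC(=O)C(=C)[C@H](OC(C)=O)[C@@H](OC(=O)C(C)=C)[C@@H](C(=C)C(=O)OC)[C@H](O[Si](C)(C)C(C)(C)C)/C=C(/CO[Si](C)(C)C(C)(C)C)CCC=C | intermediate
26 | methyl (3S,4S,5S,6R,7E)-3-acetoxy-6-hydroxy-8-(hydroxymethyl)-4-(methacryloyloxy)-5-(3-methoxy-3-oxoprop-1-en-2-yl)-2-methylidenedodeca-7,11-dienoate | COC(=O)C(=C)[C@H](OC(C)=O)[C@@H](OC(=O)C(C)=C)[C@@H](C(=C)C(=O)OC)[C@H](O)/C=C(/CO)CCC=C | intermediate (not isolated)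
27 | methyl (3S,4S)-3-acetoxy-4-{(2R,3S)-2-[(1E)-2-(hydroxymethyl)hexa-1,5-dien-1-yl]-4-methylidene-5-oxooxolan-3-yl}-4-(methacryloyloxy)-2-methylidenebutanoate | COC(=O)C(=C)[C@H](OC(C)=O)[C@@H](OC(=O)C(C)=C)[C@H]1C(=C)C(=O)O[C@@H]1/C=C(/CO)CCC=C | intermediate
28 | CNP0179134.2, methyl (3aS,4S,5S,6E,10E,11aR)-5-acetoxy-10-(hydroxymethyl)-4-(methacryloyloxy)-3-methylidene-2-oxo-2,3,3a,4,5,8,9,11a-octahydrocyclodeca[b]furan-6-carboxylate | C=C(C)C(=O)O[C@H]1[C@H]2C(=C)C(=O)O[C@@H]2/C=C(/CO)CC/C=C(/C(=O)OC)[C@@H]1OC(C)=O | target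

## Step count and risks

Total step count: 16. Longest linear sequence: 13 (steps 1–8, then 12–16); fragment 2 takes 3 steps (9–11).

**Step 12 (indium coupling).** Aldehyde 21 is a fragile α-hydroxy aldehyde. The facial bias of the C6 silyloxy centre in the allylindium is an argued expectation, not an established fact; if it opposes the chelate-controlled sense the diastereoselectivity will fall. The fallback sets out from bromide 15 and comes back at diol 23. Bromide 15 is borylated with B2pin2 and Pd2(dba)3 in THF to the isolable, configurationally fixed allylboronate methyl (2E,4R,5E)-4-[(TBS)oxy]-6-{[(TBS)oxy]methyl}-2-[(4,4,5,5-tetramethyl-1,3,2-dioxaborolan-2-yl)methyl]deca-2,5,9-trienoate F1 (same olefin geometry as 15, C6 cis to the CH2B group). F1 is added to 21 under catalysis by the chiral phosphoric acid TRIP of the appropriate hand, so that the aldehyde face is chosen by the catalyst within the same closed chair, and aqueous work-up gives 23.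

**Step 13 (selective acetylation).** The two secondary hydroxyls may not be differentiated cleanly, and the acetyl group can migrate during step 14. The fallback sets out from alcohol 19 and comes back at diester 25. O9 is masked before the coupling: p-methoxybenzyl trichloroacetimidate with catalytic camphorsulfonic acid gives methyl (3R,4E)-3-[(4-methoxybenzyl)oxy]-2-methylidenehex-4-enoate F2. Ozonolysis, through the ozonide F3 that is not isolated, gives methyl (3S)-3-[(4-methoxybenzyl)oxy]-2-methylidene-4-oxobutanoate F4. Indium coupling of F4 with 15 under alkoxy chelation gives the C8 alcohol carrying the C9 p-methoxybenzyl ether F5. Sc(OTf)3 and methacrylic anhydride give its C8 methacrylate F6. DDQ in wet CH2Cl2 frees O9 to give the C9 alcohol F7, and Ac2O in pyridine (no DMAP) gives 25.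

**Step 16 (ring-closing metathesis).** The ten-membered ring is strained, and the exocyclic methylene of the lactone can compete with the C10 methylene, which would give an eight-membered ring. The fallback sets out from open-chain diester 25 and comes back at target 28, with the ring order reversed. Metathesis is run on 25, where C13 sits on a carbon flanked by two fully substituted oxygenated carbons and is less accessible; this gives the bis-silylated ten-membered carbocycle F8. HF·pyridine then removes both silyl groups, and the resulting hydroxy ester F9, not isolated, lactonises to 28.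

## Further compounds

F1 | step 12 | methyl (2E,4R,5E)-4-[(TBS)oxy]-6-{[(TBS)oxy]methyl}-2-[(4,4,5,5-tetramethyl-1,3,2-dioxaborolan-2-yl)methyl]deca-2,5,9-trienoate | COC(=O)/C(CB1OC(C)(C)C(C)(C)O1)=C/[C@H](O[Si](C)(C)C(C)(C)C)/C=C(/CO[Si](C)(C)C(C)(C)C)CCC=C
F2 | step 13 | methyl (3R,4E)-3-[(4-methoxybenzyl)oxy]-2-methylidenehex-4-enoate | COC(=O)C(=C)[C@H](OCc1ccc(OC)cc1)/C=C/C
F3 | step 13 | ozonide of F2, methyl 2-[(S)-[(4-methoxybenzyl)oxy](5-methyl-1,2,4-trioxolan-3-yl)methyl]prop-2-enoate | COC(=O)C(=C)[C@H](OCc1ccc(OC)cc1)C1OOC(C)O1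
F4 | step 13 | methyl (3S)-3-[(4-methoxybenzyl)oxy]-2-methylidene-4-oxobutanoate | COC(=O)C(=C)[C@H](OCc1ccc(OC)cc1)C=O
F5 | step 13 | methyl (3S,4S,5R,6R,7E)-4-hydroxy-3-[(4-methoxybenzyl)oxy]-5-(3-methoxy-3-oxoprop-1-en-2-yl)-2-methylidene-6-[(TBS)oxy]-8-{[(TBS)oxy]methyl}dodeca-7,11-dienoate | COC(=O)C(=C)[C@H](OCc1ccc(OC)cc1)[C@@H](O)[C@@H](C(=C)C(=O)OC)[C@H](O[Si](C)(C)C(C)(C)C)/C=C(/CO[Si](C)(C)C(C)(C)C)CCC=C
F6 | step 13 | methyl (3S,4S,5R,6R,7E)-4-(methacryloyloxy)-3-[(4-methoxybenzyl)oxy]-5-(3-methoxy-3-oxoprop-1-en-2-yl)-2-methylidene-6-[(TBS)oxy]-8-{[(TBS)oxy]methyl}dodeca-7,11-dienoate | COC(=O)C(=C)[C@H](OCc1ccc(OC)cc1)[C@@H](OC(=O)C(C)=C)[C@@H](C(=C)C(=O)OC)[C@H](O[Si](C)(C)C(C)(C)C)/C=C(/CO[Si](C)(C)C(C)(C)C)CCC=C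
F7 | step 13 | methyl (3S,4S,5R,6R,7E)-3-hydroxy-4-(methacryloyloxy)-5-(3-methoxy-3-oxoprop-1-en-2-yl)-2-methylidene-6-[(TBS)oxy]-8-{[(TBS)oxy]methyl}dodeca-7,11-dienoate | COC(=O)C(=C)[C@H](O)[C@@H](OC(=O)C(C)=C)[C@@H](C(=C)C(=O)OC)[C@H](O[Si](C)(C)C(C)(C)C)/C=C(/CO[Si](C)(C)C(C)(C)C)CCC=C
F8 | step 16 | bis-silylated ten-membered carbocycle: the ring-closed (C1=C10) form of 25 with the C12 methyl ester still open and O6 and O15 as TBS ethers | C=C(C)C(=O)O[C@H]1[C@@H](C(=C)C(=O)OC)[C@H](O[Si](C)(C)C(C)(C)C)/C=C(/CO[Si](C)(C)C(C)(C)C)CC/C=C(/C(=O)OC)[C@@H]1OC(C)=O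
F9 | step 16 | desilylated hydroxy ester of F8 (free O6 and O15 hydroxyls, C12 methyl ester) | C=C(C)C(=O)O[C@H]1[C@@H](C(=C)C(=O)OC)[C@H](O)/C=C(/CO)CC/C=C(/C(=O)OC)[C@@H]1OC(C)=O
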